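The readings are calculated from invented constants; noise was put on by code.

Monomer in chains, divided by the chains begun, is the number-average length asked for here. The readings give the numerator but not the denominator, so the length is bracketed here.

| flask | free monomer | transfer agent | protic impurity | initiator | remark | time |
|---|---|---|---|---|---|---|
| Thursday's | 0.020 M | 0.20 mM | 1.3 mM | 0.13 mM | run made earlier |  |
| Friday's | 0.020 M | 0.20 mM | 2 mM | 0.26 mM | run made earlier |  |
| epsilon | 0.020 M | 0.200 mM | 2.00 mM | 0.13 mM |  | 3.0 min |
| theta | 0.0060 M | 0.200 mM | 2.00 mM | 0.13 mM |  | 3.0 min |

| run | time / s | monomer in chains / % | free monomer / % |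
|---|---|---|---|
| Thursday's | 10.0 | 21.7 | 71.7 |
| Thursday's | 12.0 | 25.4 | 66.7 |
| Thursday's | 25.0 | 43.1 | 49.2 |
| Thursday's | 60.0 | 66.2 | 26.7 |
| Friday's | 15.0 | 49.8 | 40.4 |
| Friday's | 30.0 | 70.5 | 19.8 |
| Friday's | 50.0 | 80.5 | 9.7 |
| Friday's | 60.0 | 83.9 | 6.2 |

(each reading ± 0.5 percentage points)

- which of the two ends with the longer chains by the average number of monomer units in a chain (chains begun, living or dead) ("neither" if they lie within 10 %) (epsilon / theta / neither)
- average number of monomer units in a chain (chains begun, living or dead) at the end, epsilon
- average number of monomer units in a chain (chains begun, living or dead) at the end, theta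

- the average divides the monomer in chains by the number of chains begun, living and dead together
- what was read earlier has a scatter of 0.5 percentage points, one standard deviation
- the earlier runs do not show the number of chains; that part of a forecast is a guess

Friday's last reading falls short of the charge by 1.98 mM, close to the 2 mM of protic impurity in that flask. Thursday's falls short by 1.42 mM against 1.3 mM. So protic impurity is read as removing free monomer about one to one.

From above: suppose each initiator begins one chain and the transfer agent begins none. Then c(free monomer) minus c(protic impurity), over c(initiator), gives 138 for epsilon and 30.8 for theta. Call this the ceiling length.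

From below: suppose each transfer agent begins a chain too, and take the share of reacting monomer already in chains at Thursday's last reading, 71.3 %, as the least reached. That gives 38.9 for epsilon and 8.64 for theta.

The two brackets do not overlap: the lower bound of epsilon stands above the ceiling of theta, so this reckoning commits to epsilon.

The forecast says epsilon, with 74 and 16.4, inside both brackets, and of the chains it says “I guess about 0.22 mM”.

The flask gives epsilon, with 124 and 28.3.

    living end + transfer agent → dead chain (kL = 86.0 L mol⁻¹ s⁻¹)
    free monomer + living end → monomer in chains + living end, rate k2*[living end]*[free monomer] (k = 240 L mol⁻¹ s⁻¹)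
    free monomer + initiator → living end + monomer in chains (k = 47.0 L mol⁻¹ s⁻¹)
    protic impurity + free monomer → quenched substrate (k = 22.0 L mol⁻¹ s⁻¹)

In epsilon at 3.00 min, living end and dead chain together stand at 0.130 mM, the initiator charge of 0.13 mM, against the forecast's 0.22 mM. The ceiling length, less the free monomer still there (9.53 % of the charge) over that same charge, gives 124.

In a neighbour of theta with 0.340 mM of transfer agent, the ceiling length holds no term for that agent and stays 30.8; less the free monomer still there (15.1 % of the charge) over the initiator charge, it gives 23.8. That neighbour flask gives 23.8, below the ceiling.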